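**Retrosynthetic overview**
1. Target ⇐ acid-mediated Friedel–Crafts closure of the C1–C8a bond in acyclic enal 10, which forms the only new ring (the central carbocycle) last and sets C1 trans to C2; MOM and TBS groups fall off in the same step.
2. Enal 10 ⇐ crossed aldol condensation (C3=C4) of aldehyde 9 with protected vanillin 4.
3. Aldehyde 9 ⇐ key step: enantioselective radical conjugate addition forming C1–C2. The α-methoxybenzyl radical from decarboxylation of acid 5 adds to the chiral iminium ion of enal 8 and sets C2.
4. Acid 5 and aldehyde 4 both come from catechol via guaiacol and vanillin; enal 8 comes from TBS-protected allyl alcohol and crotonaldehyde by cross-metathesis.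
5. Both aromatic rings are bought as catechol; no other ring is constructed.

Numbering used below: dihydronaphthalene C1 (aryl-bearing), C2 (CH2OH-bearing), C3 (CHO-bearing), C4 (vinylic CH). The target is (1S,2R), trans.

Assumption: the target is treated as the open hydroxy-aldehyde drawn in the SMILES (any lactol tautomer equilibrates with it); allyl tert-butyldimethylsilyl ether is purchased as protected allyl alcohol.

**Step 1**
Reactants: 1, catechol
Product: 2, guaiacol (2-methoxyphenol)
Conditions: MeI (1.0 equiv), K2CO3 (1.0 equiv), acetone, reflux; unreacted catechol recycled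
Reagents that add atoms: iodomethane, CI
Why: Williamson mono-O-methylation of the catechol mono-anion; the statistical by-products (catechol, veratrole) are removed by distillation.

**Step 2**
Reactants: 2, guaiacol
Product: 3, vanillin (4-hydroxy-3-methoxybenzaldehyde)
Conditions: OHC–CO2H, NaOH, H2O, 30 °C; then CuSO4 (cat.), air, NaOH, 95 °C; H3O+
Reagents that add atoms: glyoxylic acid, O=CC(=O)O
Why: para-selective electrophilic hydroxyalkylation of the phenoxide gives the mandelic acid, and Cu-mediated oxidative decarboxylation gives the aldehyde (the industrial guaiacol-to-vanillin process).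

**Step 3**
Reactants: 3, vanillin
Product: 4, 3-methoxy-4-(methoxymethoxy)benzaldehyde
Conditions: MOMCl, iPr2NEt, CH2Cl2, 0 °C → rt
Reagents that add atoms: chloromethyl methyl ether, COCCl
Why: standard phenol O-alkylation to the MOM acetal, which is base- and radical-stable but acid-labile.

**Step 4**
Reactants: 4, 3-methoxy-4-(methoxymethoxy)benzaldehyde
Product: 5, rac-2-methoxy-2-[3-methoxy-4-(methoxymethoxy)phenyl]acetic acid
Conditions: CHBr3, KOH, LiCl, MeOH/dioxane, 0–5 °C; then cold buffer to pH 3–4
Reagents that add atoms: bromoform, BrC(Br)Br; methanol, CO; potassium hydroxide, [K+].[OH-]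
Why: Jocic–Reeve reaction, in which the tribromomethyl carbinolate closes to a gem-dibromo-epoxide that methoxide opens at the benzylic carbon, and hydrolysis gives the α-methoxy acid; the new centre is racemic and is erased later.

**Step 5**
Reactants: 6, allyloxy(tert-butyl)dimethylsilane (TBS-protected allyl alcohol); 7, (E)-crotonaldehyde (3 equiv)
Product: 8, (E)-4-[(tert-butyldimethylsilyl)oxy]but-2-enal
Conditions: Hoveyda–Grubbs II (2 mol%), CH2Cl2, 40 °C
Reagents that add atoms: none
Why: E-selective olefin cross-metathesis between an allyl ether and an enal, driven by loss of propene.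

**Step 6 (key step)**
Reactants: 5, rac-2-methoxy-2-[3-methoxy-4-(methoxymethoxy)phenyl]acetic acid (1.5 equiv); 8, (E)-4-[(tert-butyldimethylsilyl)oxy]but-2-enal
Product: 9, (3R)-4-[(tert-butyldimethylsilyl)oxy]-3-{methoxy[3-methoxy-4-(methoxymethoxy)phenyl]methyl}butanal (about 1:1 epimers at the benzylic OMe carbon)
Conditions: (R)-2-{bis[3,5-bis(trifluoromethyl)phenyl][(tert-butyldimethylsilyl)oxy]methyl}-4,4-difluoropyrrolidine (20 mol%), 4CzIPN (3 mol%), MeCN, 456 nm LEDs, 10 °C
Reagents that add atoms: none
Why: Proposed new method: excited 4CzIPN oxidises the carboxylate of 5 (the iminium counter-ion), CO2 is lost, and the nucleophilic α-methoxybenzyl radical adds to the β-carbon of the chiral iminium ion of 8 on the face left open by the (R)-diarylprolinol silyl ether (standard steric-shielding model), after which 4CzIPN•− reduces the α-iminyl radical cation to the enamine and hydrolysis releases 9 with C2 set as R; the closest known reaction types are iminium-ion/photoredox enantioselective radical conjugate addition to enals and photoredox decarboxylative Giese addition of α-alkoxy acids.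

**Step 7**
Reactants: 9, the (3R)-aldehyde; 4, 3-methoxy-4-(methoxymethoxy)benzaldehyde (2 equiv)
Product: 10, (2E)-2-[(2R)-3-[(tert-butyldimethylsilyl)oxy]-1-methoxy-1-[3-methoxy-4-(methoxymethoxy)phenyl]propan-2-yl]-3-[3-methoxy-4-(methoxymethoxy)phenyl]prop-2-enal
Conditions: pyrrolidine (30 mol%), PhCO2H (30 mol%), toluene, 60 °C
Reagents that add atoms: none
Why: amine-catalysed crossed aldol (Mannich–elimination) condensation gives the E α-substituted cinnamaldehyde, with the aryl group cis to C2; the C2 stereocentre is not enolisable in 9 and is only cross-conjugated in 10, so it is not epimerised.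

**Step 8**
Reactants: 10, the (2E,2R)-enal
Product: 11, target, (1S,2R)-7-hydroxy-1-(4-hydroxy-3-methoxyphenyl)-2-(hydroxymethyl)-6-methoxy-1,2-dihydronaphthalene-3-carbaldehyde
Conditions: TFA/CH2Cl2/H2O (10:10:1), 0 °C → rt; then aq. NaHCO3/MeOH
Reagents that add atoms: none
Why: ionisation of the p-oxygenated benzylic methyl ether gives a cation (quinone-methide-like once the MOM group is lost) that undergoes 6-ring Friedel–Crafts alkylation para to the OMe of the cinnamyl ring, with the aryl group going trans to the C2 substituent to set C1 as S, while the same acid cleaves both aryl MOM ethers and the primary TBS ether.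

**Compound list**
1 | catechol | Oc1ccccc1O | starting material
2 | guaiacol | COc1ccccc1O | intermediate
3 | vanillin | COc1cc(C=O)ccc1O | intermediate
4 | 3-methoxy-4-(methoxymethoxy)benzaldehyde | COCOc1ccc(C=O)cc1OC | intermediate
5 | rac-2-methoxy-2-[3-methoxy-4-(methoxymethoxy)phenyl]acetic acid | COCOc1ccc(C(OC)C(=O)O)cc1OC | intermediate
6 | allyloxy(tert-butyl)dimethylsilane | C=CCO[Si](C)(C)C(C)(C)C | starting material
7 | (E)-crotonaldehyde | C/C=C/C=O | starting material
8 | (E)-4-[(tert-butyldimethylsilyl)oxy]but-2-enal | O=C/C=C/CO[Si](C)(C)C(C)(C)C | intermediate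
9 | (3R)-4-[(tert-butyldimethylsilyl)oxy]-3-{methoxy[3-methoxy-4-(methoxymethoxy)phenyl]methyl}butanal | O=CC[C@H](CO[Si](C)(C)C(C)(C)C)C(OC)c1ccc(OCOC)c(OC)c1 | intermediate
10 | (2E)-2-[(2R)-3-[(tert-butyldimethylsilyl)oxy]-1-methoxy-1-[3-methoxy-4-(methoxymethoxy)phenyl]propan-2-yl]-3-[3-methoxy-4-(methoxymethoxy)phenyl]prop-2-enal | O=C/C(=C/c1ccc(OCOC)c(OC)c1)[C@H](CO[Si](C)(C)C(C)(C)C)C(OC)c1ccc(OCOC)c(OC)c1 | intermediate
11 | (1S,2R)-7-hydroxy-1-(4-hydroxy-3-methoxyphenyl)-2-(hydroxymethyl)-6-methoxy-1,2-dihydronaphthalene-3-carbaldehyde | COc1cc([C@H]2c3cc(O)c(OC)cc3C=C(C=O)[C@@H]2CO)ccc1O | target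

**Totals**
Total steps: 8. Longest linear sequence: 7 (steps 1, 2, 3, 4, 6, 7, 8).

**Three steps most likely to fail**
1. Step 6. The risks are racemic background addition to free enal, over-oxidation of the radical back to aldehyde 4, and low reactivity of the stabilised radical. Fallback: replace iminium activation with two-point chiral Lewis-acid activation. Use the N-acyl-3,5-dimethylpyrazole of (E)-4-(TBSO)but-2-enoic acid with a chiral-at-rhodium (or Mg–bisoxazoline) catalyst and the same decarboxylative radical, then reduce the acylpyrazole to aldehyde 9 with DIBAL.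
2. Step 8. The protonated enal deactivates the attacking ring, E1 elimination and reprotonation at C2 could erode ee, and MOM-derived electrophiles could alkylate the phenols. Fallback: switch to a quinone-methide cyclisation. Carry the pendant-ring phenol through with an orthogonal group (for example allyl), free it selectively, and ionise under near-neutral conditions where the enal is not protonated; then remove the remaining groups.
3. Step 7. The risks are self-condensation of 9 and the low electrophilicity of the electron-rich aldehyde 4. Fallback: move to lactone enolate chemistry. Pinnick-oxidise 9, desilylate and lactonise to the β-substituted γ-butyrolactone, run an LDA aldol with 4 followed by dehydration (MsCl/Et3N, DBU), cyclise as in step 8, and finish by DIBAL reduction of the lactone to the hydroxy-aldehyde.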